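(The readings are simulated with constants of no real substance; noise was put on by code.)

Target that is made and used at once cannot climb past the level where the two rates are equal, so we count turnovers: substrate turned into target per hour, over the fraction of target used per hour.

| flask | substrate | reagent | remark | time |
|---|---|---|---|---|
| blue | 0.32 M | 0.96 M | the very flask that is asked about, followed so far |  |
| amber | 0.21 M | 0.96 M | run made earlier |  |
| flask | 0.32 M | 0.960 M |  | 3.0 d |

- blue (time / h: target / %, substrate / %): 8.00: 12.0, 81.9; 10.0: 14.9, 77.6; 12.0: 16.2, 74.3; 15.0: 18.8, 66.7; 20.0: 19.5, 57.9
- amber (time / h: target / %, substrate / %): 8.00: 13.4, 81.7; 12.0: 18.2, 74.2; 20.0: 22.0, 60.3; 30.0: 26.5, 45.6; 48.0: 25.6, 27.9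

(standard deviation of a reading: 0.5 percentage points)

1. the best time, 3.0 d at the latest, for target
2. the amount of target, in percent of the substrate charged, at that time

- a species is counted by the substrate in it: one side product counts as two
- steps under discussion: target <-> isomer of the product; substrate + target -> side product; substrate + reagent -> target + released group

Amber's first reading gives substrate a rate of 0.0253 /h, which we take as the main step with reagent at its charge, a pseudo-first-order reading and a little high. Amber's target reads nearly flat over its last two readings, so we take making as equal to using there, which gives a loss per target of 0.0356 /h at [substrate] = 0.0772 M. Blue, the asked flask followed so far, still rises from 12.0 h to 20.0 h, and making minus that rise gives 0.0704 /h at 0.212 M. A line through both splits the loss into 0.259 /M/h times [substrate] plus 0.0156 /h. So the break-even target of blue at 20.0 h, the making rate over that loss, is 23.0%, above the 19.5% read. Target climbs while this level sinks with substrate; splitting the gap, we set their meeting at 21.2%, which needs [substrate] = 0.139 M, and blue's substrate decay of 0.0312 /h reaches that at 1.22 d. The weak link is blue's small rise, given a scatter of 0.5 percentage points per reading; taken from 8.00 h instead, the level at that substrate reads 21.4%, so our number stands.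

The forecast, reckoned apart from ours, says 22% at 1.4 d, later than ours: “The maximum is flat.” The flask gives 21.4% at 1.36 d.

    target ⇌ isomer of the product (K = 22.0, k = 3.10 × 10⁻⁴ /min)
    substrate + target → side product (k = 0.00230 /M/min)
    substrate + reagent → target + released group (k = 3.90 × 10⁻⁴ /M/min)

At 0.300 d the flask held 83.7% of substrate, 11.8% of target and 3.72% of side product. At 1.36 d, with 40.6% of substrate, side product stood at 28.3% and the isomer of the product at 9.69%, and by 3.00 d target had fallen to 16.9%. Our level at that best-time substrate reads 20.8%, beside 21.4% in the flask. Scaled to a neighbour flask charged with 0.38 M of reagent, at substrate as charged, it reads 10.1%, and that neighbour's target peaked at 9.80%.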